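## Retrosynthetic overview

- Enabling feature: in the 1,2-dioxane ring (O1–O2–C3–C4–C5–C6) both carbons bonded to the peroxide oxygens are latent carbonyl carbons (C3 an aldehyde carbon carrying the propanoate arm, C6 a methyl-ketone carbon carrying the C16 side chain), and C4–C5 is an unsubstituted CH2–CH2 bridge. The ring can therefore be made from two peroxycarbenium ions and a cis-vinylene dianion equivalent.
- Key disconnection (C3–C4 and C5–C6): a silylperoxy acetal of methyl (R)-2-methyl-3-oxopropanoate, (Z)-Bu3Sn–CH=CH–SiMe3 and the side-chain methyl ketone are joined in one pot to the 3,6-dihydro-1,2-dioxine; diimide and desilylation finish.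
- Side-chain ketone: Wittig union (chain C5'=C6', saturated later) of a phosphonium salt from (R)-3-bromo-2-methylpropan-1-ol with a β-peroxy aldehyde.
- Stereocentres: the tertiary hydroperoxide from (R)-linalool (hydroboration, oxetane, invertive opening with H2O2); C2 from an oxazolidinone-controlled acetal alkylation; C3 and C6 in the key step.
- Ring order: oxetane (temporary, step 10, opened in step 11), then 3,6-dihydro-1,2-dioxine (step 17), then 1,2-dioxane (step 18).

Key step: step 17

Remark on the chemistry: the acetal carbon of 5 and 6 is deliberately carried as a mixture of epimers, because step 17 makes it planar; commercial (R)-linalool and (R)-3-bromo-2-methylpropan-1-ol are assumed enantiopure.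

## Route

Step 1
Reactants: 1 (4S)-4-benzyl-3-propanoyl-1,3-oxazolidin-2-one
Product: 3 (4S)-4-benzyl-3-[(2R)-3,3-dimethoxy-2-methylpropanoyl]-1,3-oxazolidin-2-one, via chlorotitanium enolate 2 (not isolated)
Conditions: TiCl4 (1.05 equiv), i-Pr2NEt (1.1 equiv), CH2Cl2, 0 °C; then HC(OMe)3 (2 equiv), 0 °C
Reagents that add atoms: trimethyl orthoformate COC(OC)OC
Why: Alkylation of the chelated chlorotitanium Z-enolate by the dimethoxycarbenium ion released from the orthoester (auxiliary-controlled SN1-type enolate alkylation) occurs on the face away from the benzyl group and so sets C2 as R.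

Step 2
Reactants: 3 (4S)-4-benzyl-3-[(2R)-3,3-dimethoxy-2-methylpropanoyl]-1,3-oxazolidin-2-one
Product: 4 methyl (2R)-3,3-dimethoxy-2-methylpropanoate
Conditions: MeMgBr (1.2 equiv), MeOH, CH2Cl2, 0 °C
Reagents that add atoms: methanol CO
Why: Transesterification (auxiliary cleavage) by bromomagnesium methoxide attacks the exocyclic imide carbonyl at 0 °C, and the weakly basic, short reaction leaves the acetal and the C2 centre unchanged.

Step 3
Reactants: 4 methyl (2R)-3,3-dimethoxy-2-methylpropanoate
Product: 5 methyl (2R)-3-hydroperoxy-3-methoxy-2-methylpropanoate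
Conditions: anhydrous H2O2 in Et2O (5 equiv), BF3·OEt2 (0.2 equiv), 0 °C
Reagents that add atoms: hydrogen peroxide OO
Why: Acid-catalysed perhydrolysis of the acetal (trans-acetalisation through the oxocarbenium ion) replaces one OMe by OOH; the acetal carbon is formed as both epimers, which does not matter because it is made planar again in step 17, and C2 is not involved.

Step 4
Reactants: 5 methyl (2R)-3-hydroperoxy-3-methoxy-2-methylpropanoate
Product: 6 methyl (2R)-3-methoxy-2-methyl-3-[(triethylsilyl)peroxy]propanoate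
Conditions: Et3SiCl, imidazole, CH2Cl2, 0 °C
Reagents that add atoms: chlorotriethylsilane CC[Si](Cl)(CC)CC
Why: O-Silylation of the hydroperoxide with the silyl chloride and imidazole gives the silylperoxy acetal, the usual bench-stable precursor of a peroxycarbenium ion.

Step 5
Reactants: 7 ethyne; 8 tributyl(trimethylsilyl)stannane
Product: 9 (Z)-tributyl[2-(trimethylsilyl)ethenyl]stannane
Conditions: Pd(PPh3)4 (2 mol %), THF, 60 °C, sealed vessel
Reagents that add atoms: none
Why: Palladium-catalysed silylstannation of an alkyne (oxidative addition of Si–Sn to zerovalent palladium, syn insertion of ethyne, reductive elimination) delivers both metals to the same face and so gives only the Z isomer.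

Step 6
Reactants: 10 2-(2-bromoethyl)-2-methyl-1,3-dioxolane; 11 (2R)-3-bromo-2-methylpropan-1-ol
Product: 13 (2S)-2-methyl-5-(2-methyl-1,3-dioxolan-2-yl)pentan-1-ol, via Grignard reagent 12 (not isolated)
Conditions: 10, Mg, THF, 30 °C; then 11 (0.4 equiv relative to 12), Li2CuCl4 (3 mol %), THF, −20 → 0 °C
Reagents that add atoms: none
Why: Copper-catalysed cross-coupling of a Grignard reagent with a primary alkyl bromide (Kochi-type) is run on the magnesium alkoxide of 11, and the stereocentre is a spectator whose descriptor changes from R to S only because the priorities change.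

Step 7
Reactants: 13 (2S)-2-methyl-5-(2-methyl-1,3-dioxolan-2-yl)pentan-1-ol
Product: 14 2-[(4S)-5-iodo-4-methylpentyl]-2-methyl-1,3-dioxolane
Conditions: I2, PPh3, imidazole, CH2Cl2, 0 °C → rt
Reagents that add atoms: iodine II
Why: Appel-type iodination converts the primary alcohol into the iodide through the alkoxyphosphonium ion without touching the ketal or the stereocentre.

Step 8
Reactants: 14 2-[(4S)-5-iodo-4-methylpentyl]-2-methyl-1,3-dioxolane
Product: 15 [(2S)-2-methyl-5-(2-methyl-1,3-dioxolan-2-yl)pentyl]triphenylphosphonium iodide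
Conditions: PPh3 (2 equiv), K2CO3 (cat.), MeCN, 80 °C
Reagents that add atoms: triphenylphosphine c1ccc(cc1)P(c1ccccc1)c1ccccc1
Why: SN2 quaternisation of triphenylphosphine by the primary iodide gives the phosphonium salt, and the dioxolane keeps the ketone from a later intramolecular Wittig reaction.

Step 9
Reactants: 16 (3R)-3,7-dimethylocta-1,6-dien-3-ol
Product: 18 (3R)-3,7-dimethyloct-6-ene-1,3-diol, via B-alkyl-9-borabicyclononane 17 (not isolated)
Conditions: 9-BBN (1.5 equiv), THF, 0 °C → rt; then NaOH, H2O2, 0 °C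
Reagents that add atoms: hydrogen peroxide OO
Why: Anti-Markovnikov hydroboration–oxidation with the bulky borane selects the monosubstituted vinyl group over the trisubstituted alkene and leaves the carbinol centre untouched.

Step 10
Reactants: 18 (3R)-3,7-dimethyloct-6-ene-1,3-diol
Product: 20 (2R)-2-methyl-2-(4-methylpent-3-en-1-yl)oxetane, via primary tosylate 19 (not isolated)
Conditions: n-BuLi (1.0 equiv), THF, 0 °C; TsCl (1.0 equiv), 0 °C; n-BuLi (1.0 equiv), 0 → 60 °C
Reagents that add atoms: none
Why: Selective sulfonylation of the primary alkoxide and intramolecular Williamson etherification by the tertiary alkoxide (4-exo-tet) close the oxetane with retention at the carbinol carbon, whose C–O bond is never broken.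

Step 11
Reactants: 20 (2R)-2-methyl-2-(4-methylpent-3-en-1-yl)oxetane
Product: 21 (3S)-3-hydroperoxy-3,7-dimethyloct-6-en-1-ol
Conditions: anhydrous H2O2 in Et2O (10 equiv), Me3SiOTf (0.3 equiv), Et2O, −78 → −40 °C
Reagents that add atoms: hydrogen peroxide OO
Why: Lewis-acid-promoted opening of the 2,2-disubstituted oxetane by H2O2 takes place at the tertiary carbon of the silylated oxonium ion with inversion (SN2-like substitution), which turns the R carbinol configuration of linalool into the S hydroperoxide needed here.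

Step 12
Reactants: 21 (3S)-3-hydroperoxy-3,7-dimethyloct-6-en-1-ol
Product: 22 (3S)-3-[(2-methoxypropan-2-yl)peroxy]-3,7-dimethyloct-6-en-1-ol
Conditions: 2-methoxypropene (1.1 equiv), PPTS (2 mol %), CH2Cl2, −20 → 0 °C
Reagents that add atoms: 2-methoxypropene C=C(C)OC
Why: Acid-catalysed addition to the enol ether (peroxyketal formation) occurs on the hydroperoxide, the more acidic and more nucleophilic OH group, so that the primary alcohol stays free.

Step 13
Reactants: 22 (3S)-3-[(2-methoxypropan-2-yl)peroxy]-3,7-dimethyloct-6-en-1-ol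
Product: 23 (3S)-3-[(2-methoxypropan-2-yl)peroxy]-3,7-dimethyloct-6-enal
Conditions: Dess–Martin periodinane (1.3 equiv), NaHCO3, CH2Cl2, 0 °C
Reagents that add atoms: none
Why: Dess–Martin oxidation under buffered conditions gives the β-peroxy aldehyde without base, so that β-elimination of the peroxide is avoided.

Step 14
Reactants: 15 [(2S)-2-methyl-5-(2-methyl-1,3-dioxolan-2-yl)pentyl]triphenylphosphonium iodide; 23 (3S)-3-[(2-methoxypropan-2-yl)peroxy]-3,7-dimethyloct-6-enal
Product: 25 2-[(4S,5Z,8S)-8-[(2-methoxypropan-2-yl)peroxy]-4,8,12-trimethyltrideca-5,11-dien-1-yl]-2-methyl-1,3-dioxolane, via phosphonium ylide 24 (not isolated)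
Conditions: 15, NaN(SiMe3)2 (0.98 equiv), THF, −78 → 0 °C; then 23, −78 °C → rt
Reagents that add atoms: none
Why: Wittig olefination with a non-stabilised ylide under salt-free conditions gives the Z alkene (the geometry is erased in step 18), is fast at low temperature and is tolerated by the di-tertiary peroxyketal.

Step 15
Reactants: 25 2-[(4S,5Z,8S)-8-[(2-methoxypropan-2-yl)peroxy]-4,8,12-trimethyltrideca-5,11-dien-1-yl]-2-methyl-1,3-dioxolane
Product: 26 (6S,7Z,10S)-10-hydroperoxy-6,10,14-trimethylpentadeca-7,13-dien-2-one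
Conditions: PPTS (0.2 equiv), acetone/H2O (10:1), 45 °C
Reagents that add atoms: water O
Why: Acid-catalysed hydrolysis of the two ketals (dioxolane and peroxyketal) in aqueous acetone frees the ketone and the tertiary hydroperoxide, which is stable to mild acid.

Step 16
Reactants: 26 (6S,7Z,10S)-10-hydroperoxy-6,10,14-trimethylpentadeca-7,13-dien-2-one
Product: 27 (6S,7Z,10S)-10-[(tert-butyldimethylsilyl)peroxy]-6,10,14-trimethylpentadeca-7,13-dien-2-one
Conditions: t-BuMe2SiCl (1.3 equiv), imidazole (2.5 equiv), DMF, 0 °C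
Reagents that add atoms: tert-butyl(chloro)dimethylsilane CC(C)(C)[Si](C)(C)Cl
Why: O-Silylation turns the hydroperoxide into a hindered tertiary silyl peroxide that is inert to silyl triflate at low temperature and can be removed with fluoride.

Step 17
Reactants: 6 methyl (2R)-3-methoxy-2-methyl-3-[(triethylsilyl)peroxy]propanoate; 9 (Z)-tributyl[2-(trimethylsilyl)ethenyl]stannane; 27 (6S,7Z,10S)-10-[(tert-butyldimethylsilyl)peroxy]-6,10,14-trimethylpentadeca-7,13-dien-2-one
Product: 29 methyl (2R)-2-[(3S,6R)-6-[(4S,5Z,8S)-8-[(tert-butyldimethylsilyl)peroxy]-4,8,12-trimethyltrideca-5,11-dien-1-yl]-6-methyl-3,6-dihydro-1,2-dioxin-3-yl]propanoate, via allylic silyl peroxide 28 (not isolated)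
Conditions: one pot: 6 (1.3 equiv), 9 (1.25 equiv), Me3SiOTf (1.35 equiv), 2,6-di-tert-butyl-4-methylpyridine (0.3 equiv), CH2Cl2, −78 °C; then 27 (1.0 equiv), Me3SiOTf (0.3 equiv), −78 → −30 °C; NaHCO3 quench
Reagents that add atoms: none
Why: Proposed new method: Me3SiOTf ionises the C–OMe bond of 6 (both epimers) to one silylperoxy-stabilised carbenium ion at C3, which the tin-bearing carbon of 9 attacks (β-tin-stabilised cation, loss of Bu3Sn+ with retention of the Z geometry) to give the allylic silyl peroxide 28; when ketone 27 is then added, the silyl peroxide condenses with the silyl-activated carbonyl to a peroxy hemiketal silyl ether that ionises to the peroxycarbenium ion at C6, and the vinylsilane closes the ring at its silicon-bearing carbon with loss of Me3Si+, which regenerates the silyl triflate. The closest known reaction types are the Lewis-acid additions of allylsilanes and alkenes to peroxycarbenium ions, the silyl-triflate condensation of silyl peroxides with ketones used to make 1,2,4-trioxanes, and the vinylsilane-terminated oxocarbenium (silyl-Prins) cyclisation to 3,6-dihydro-2H-pyrans, of which this is the peroxy homologue. The single ring closes in a 6-endo-trig mode with respect to the vinylsilane (the C=O+ bond also lies inside the ring) through a chair-like transition state. C3 is set in the intermolecular step under Felkin–Anh control by C2 (ester antiperiplanar to the nucleophile, non-chelating silyl Lewis acid), which gives the 2,3-syn relationship; C6 is set in the ring closure relative to C3, with the C3 substituent and the long chain (anti to the O–O bond in the peroxycarbenium ion) pseudo-equatorial and the methyl pseudo-axial. The step needs C3 to be alkylated before C6 and each cation to meet the right terminus: the ketone is withheld until the acetal is consumed, 9 is used in no excess over 6, the stannyl end is far more nucleophilic than the silyl end, and the side-chain alkenes and the hindered tertiary silyl peroxide are too remote or too hindered to compete with a six-membered closure. Both acetal epimers of 6 and both geometries of the C6 cation (which equilibrate through the hemiketal) should funnel into one product, so the step is stereoconvergent.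

Step 18
Reactants: 29 methyl (2R)-2-[(3S,6R)-6-[(4S,5Z,8S)-8-[(tert-butyldimethylsilyl)peroxy]-4,8,12-trimethyltrideca-5,11-dien-1-yl]-6-methyl-3,6-dihydro-1,2-dioxin-3-yl]propanoate
Product: 31 methyl (2R)-2-[(3S,6R)-6-[(4S,8R)-8-[(tert-butyldimethylsilyl)peroxy]-4,8,12-trimethyltridec-11-en-1-yl]-6-methyl-1,2-dioxan-3-yl]propanoate, via ring-saturated diene 30 (not isolated)
Conditions: KO2C–N=N–CO2K (excess, in portions), AcOH (slow addition), CH2Cl2, 0 °C → rt, stopped when 29 and 30 are consumed
Reagents that add atoms: none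
Why: Diimide reduction (concerted syn transfer of H2 from HN=NH generated from the azodicarboxylate) saturates C=C bonds without cleaving O–O bonds and reduces the two cis-disubstituted alkenes, the allylically dioxygenated ring alkene first, faster than the trisubstituted alkene; no stereocentre is created.

Step 19
Reactants: 31 methyl (2R)-2-[(3S,6R)-6-[(4S,8R)-8-[(tert-butyldimethylsilyl)peroxy]-4,8,12-trimethyltridec-11-en-1-yl]-6-methyl-1,2-dioxan-3-yl]propanoate
Product: 32 methyl (2R)-2-[(3S,6R)-6-[(4R,8R)-8-hydroperoxy-4,8,12-trimethyltridec-11-en-1-yl]-6-methyl-1,2-dioxan-3-yl]propanoate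
Conditions: HF·pyridine, pyridine, THF, 0 °C
Reagents that add atoms: none
Why: Fluoride-induced cleavage of the Si–O bond of the silyl peroxide (desilylation) under buffered, non-basic conditions frees the tertiary hydroperoxide without base-induced opening of the β-peroxy ester or epimerisation at C2.

## Compound list

1 | (4S)-4-benzyl-3-propanoyl-1,3-oxazolidin-2-one | CCC(=O)N1[C@@H](Cc2ccccc2)COC1=O | starting material
2 | chlorotitanium Z-enolate of 1, trichloro{[(1Z)-1-[(4S)-4-benzyl-2-oxo-1,3-oxazolidin-3-yl]prop-1-en-1-yl]oxy}titanium | C/C=C(\O[Ti](Cl)(Cl)Cl)N1[C@@H](Cc2ccccc2)COC1=O | intermediate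
3 | (4S)-4-benzyl-3-[(2R)-3,3-dimethoxy-2-methylpropanoyl]-1,3-oxazolidin-2-one | COC(OC)[C@@H](C)C(=O)N1[C@@H](Cc2ccccc2)COC1=O | intermediate
4 | methyl (2R)-3,3-dimethoxy-2-methylpropanoate | COC(OC)[C@@H](C)C(=O)OC | intermediate
5 | methyl (2R)-3-hydroperoxy-3-methoxy-2-methylpropanoate (both C3 epimers) | COC(OO)[C@@H](C)C(=O)OC | intermediate
6 | methyl (2R)-3-methoxy-2-methyl-3-[(triethylsilyl)peroxy]propanoate (both C3 epimers) | COC(OO[Si](CC)(CC)CC)[C@@H](C)C(=O)OC | intermediate
7 | ethyne | C#C | starting material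
8 | tributyl(trimethylsilyl)stannane | CCCC[Sn](CCCC)(CCCC)[Si](C)(C)C | starting material
9 | (Z)-tributyl[2-(trimethylsilyl)ethenyl]stannane | C[Si](C)(C)/C=C\[Sn](CCCC)(CCCC)CCCC | intermediate
10 | 2-(2-bromoethyl)-2-methyl-1,3-dioxolane | CC1(CCBr)OCCO1 | starting material
11 | (2R)-3-bromo-2-methylpropan-1-ol | OC[C@@H](C)CBr | starting material
12 | bromo[2-(2-methyl-1,3-dioxolan-2-yl)ethyl]magnesium | CC1(CC[Mg]Br)OCCO1 | intermediate
13 | (2S)-2-methyl-5-(2-methyl-1,3-dioxolan-2-yl)pentan-1-ol | OC[C@@H](C)CCCC1(C)OCCO1 | intermediate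
14 | 2-[(4S)-5-iodo-4-methylpentyl]-2-methyl-1,3-dioxolane | IC[C@@H](C)CCCC1(C)OCCO1 | intermediate
15 | [(2S)-2-methyl-5-(2-methyl-1,3-dioxolan-2-yl)pentyl]triphenylphosphonium iodide | [I-].c1ccc(cc1)[P+](c1ccccc1)(c1ccccc1)C[C@@H](C)CCCC1(C)OCCO1 | intermediate
16 | (3R)-3,7-dimethylocta-1,6-dien-3-ol, (R)-linalool | C=C[C@](C)(O)CCC=C(C)C | starting material
17 | 9-[(3S)-3-hydroxy-3,7-dimethyloct-6-en-1-yl]-9-borabicyclo[3.3.1]nonane (drawn with the free tertiary alcohol) | CC(C)=CCC[C@@](C)(O)CCB1C2CCCC1CCC2 | intermediate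
18 | (3R)-3,7-dimethyloct-6-ene-1,3-diol | OCC[C@](C)(O)CCC=C(C)C | intermediate
19 | (3R)-3-hydroxy-3,7-dimethyloct-6-en-1-yl 4-methylbenzenesulfonate | Cc1ccc(cc1)S(=O)(=O)OCC[C@](C)(O)CCC=C(C)C | intermediate
20 | (2R)-2-methyl-2-(4-methylpent-3-en-1-yl)oxetane | C[C@@]1(CCC=C(C)C)CCO1 | intermediate
21 | (3S)-3-hydroperoxy-3,7-dimethyloct-6-en-1-ol | OCC[C@](C)(CCC=C(C)C)OO | intermediate
22 | (3S)-3-[(2-methoxypropan-2-yl)peroxy]-3,7-dimethyloct-6-en-1-ol | OCC[C@](C)(CCC=C(C)C)OOC(C)(C)OC | intermediate
23 | (3S)-3-[(2-methoxypropan-2-yl)peroxy]-3,7-dimethyloct-6-enal | O=CC[C@](C)(CCC=C(C)C)OOC(C)(C)OC | intermediate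
24 | [(2S)-2-methyl-5-(2-methyl-1,3-dioxolan-2-yl)pentylidene]triphenyl-λ5-phosphane | c1ccc(cc1)P(c1ccccc1)(c1ccccc1)=C[C@@H](C)CCCC1(C)OCCO1 | intermediate
25 | 2-[(4S,5Z,8S)-8-[(2-methoxypropan-2-yl)peroxy]-4,8,12-trimethyltrideca-5,11-dien-1-yl]-2-methyl-1,3-dioxolane | CC1(CCC[C@H](C)/C=C\C[C@](C)(CCC=C(C)C)OOC(C)(C)OC)OCCO1 | intermediate
26 | (6S,7Z,10S)-10-hydroperoxy-6,10,14-trimethylpentadeca-7,13-dien-2-one | CC(=O)CCC[C@H](C)/C=C\C[C@](C)(CCC=C(C)C)OO | intermediate
27 | (6S,7Z,10S)-10-[(tert-butyldimethylsilyl)peroxy]-6,10,14-trimethylpentadeca-7,13-dien-2-one | CC(=O)CCC[C@H](C)/C=C\C[C@](C)(CCC=C(C)C)OO[Si](C)(C)C(C)(C)C | intermediate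
28 | methyl (2R,3R,4Z)-2-methyl-3-[(triethylsilyl)peroxy]-5-(trimethylsilyl)pent-4-enoate | COC(=O)[C@H](C)[C@@H](OO[Si](CC)(CC)CC)/C=C\[Si](C)(C)C | intermediate
29 | methyl (2R)-2-[(3S,6R)-6-[(4S,5Z,8S)-8-[(tert-butyldimethylsilyl)peroxy]-4,8,12-trimethyltrideca-5,11-dien-1-yl]-6-methyl-3,6-dihydro-1,2-dioxin-3-yl]propanoate | COC(=O)[C@H](C)[C@@H]1C=C[C@@](C)(CCC[C@H](C)/C=C\C[C@](C)(CCC=C(C)C)OO[Si](C)(C)C(C)(C)C)OO1 | intermediate
30 | methyl (2R)-2-[(3S,6R)-6-[(4S,5Z,8S)-8-[(tert-butyldimethylsilyl)peroxy]-4,8,12-trimethyltrideca-5,11-dien-1-yl]-6-methyl-1,2-dioxan-3-yl]propanoate | COC(=O)[C@H](C)[C@@H]1CC[C@@](C)(CCC[C@H](C)/C=C\C[C@](C)(CCC=C(C)C)OO[Si](C)(C)C(C)(C)C)OO1 | intermediate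
31 | methyl (2R)-2-[(3S,6R)-6-[(4S,8R)-8-[(tert-butyldimethylsilyl)peroxy]-4,8,12-trimethyltridec-11-en-1-yl]-6-methyl-1,2-dioxan-3-yl]propanoate | COC(=O)[C@H](C)[C@@H]1CC[C@@](C)(CCC[C@H](C)CCC[C@](C)(CCC=C(C)C)OO[Si](C)(C)C(C)(C)C)OO1 | intermediate
32 | methyl (2R)-2-[(3S,6R)-6-[(4R,8R)-8-hydroperoxy-4,8,12-trimethyltridec-11-en-1-yl]-6-methyl-1,2-dioxan-3-yl]propanoate | COC(=O)[C@H](C)[C@@H]1CC[C@@](C)(CCC[C@H](C)CCC[C@](C)(CCC=C(C)C)OO)OO1 | target

## Step count and risks

Total step count: 19. Longest linear sequence: 11 steps (16 to 32, steps 9 to 19).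

Steps most likely to fail:

1. Step 17 (Proposed new method). The cations may be captured out of sequence or by the wrong partner: the silylperoxy oxygen may close onto the β-metallo cation to give a 1,2-dioxolane, the C6 cation may be trapped intermolecularly, or the vinylsilane may be protodesilylated before ring closure. Facial selection at C3 or C6 may also be weak. The fallback uses known chemistry only and closes the ring by the established intramolecular oxa-Michael addition of a tertiary hydroperoxide to a 2-methyl-2-enoate. It sets out from 27. Hemiperketalisation with H2O2·urea in MeOH/HC(OMe)3 (cat. Sc(OTf)3) should give (6S,7Z,10S)-10-[(tert-butyldimethylsilyl)peroxy]-2-hydroperoxy-2-methoxy-6,10,14-trimethylpentadeca-7,13-diene F1, which is silylated (Et3SiCl, imidazole) to the triethylsilyl peroxyketal F2. Lewis-acid allylation of this peroxyketal with allyltributylstannane (Me3SiOTf, −78 °C, Hosomi–Sakurai type; loss of tin should outrun dioxolane closure) should give the tertiary homoallyl silyl peroxide (8S,9Z,12S)-12-[(tert-butyldimethylsilyl)peroxy]-4,8,12,16-tetramethyl-4-[(triethylsilyl)peroxy]heptadeca-1,9,15-triene F3 as both epimers at the new quaternary carbon. Hydroboration of the terminal alkene with 9-BBN and oxidation with NaBO3 give the primary alcohol F4, Dess–Martin oxidation the aldehyde F5, and Wittig reaction with methyl 2-(triphenyl-λ5-phosphanylidene)propanoate the E-enoate F6. HF·pyridine frees both hydroperoxides to the bis-hydroperoxide F7, and Et2NH in CF3CH2OH closes the ring (6-exo-trig) to the 1,2-dioxane F8. Its chain alkene is reduced with diimide as in step 18, and the route comes back at 32. This sequence controls neither C6 nor C2, so 32 has to be separated from its ring diastereomers by preparative chromatography.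

2. Step 18. The trisubstituted alkene may be over-reduced while the slower acyclic cis-alkene is still being consumed. The fallback sets out from 29: the diimide reduction is interrupted at 30, since the ring alkene should react first. The remaining Z-alkene is then saturated by homogeneous hydrogenation (H2, RhCl(PPh3)3, benzene/EtOH, rt), which discriminates cis-disubstituted from trisubstituted alkenes more sharply than diimide and should leave the hindered saturated peroxides alone. It comes back at 31 and makes no new compound.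

3. Step 11. Part of the substitution may leak through an ionised (SN1) pathway, with partial loss of configuration at the tertiary centre or participation of the alkene. The fallback sets out from 21 of eroded purity and restores purity by resolution instead of forcing the substitution. 21 is ketalised with (1R,2S)-2-phenylcyclohexyl prop-1-en-2-yl ether (PPTS, CH2Cl2, 0 °C) to (3S)-3,7-dimethyl-3-[(2-{[(1R,2S)-2-phenylcyclohexyl]oxy}propan-2-yl)peroxy]oct-6-en-1-ol F9 and its (3R) diastereomer. These are separated by chromatography (classical resolution of a hydroperoxide as diastereomeric perketals). Hydrolysis of F9 with aqueous acetic acid comes back at 21.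

Further compounds
F1 | step 17 | (6S,7Z,10S)-10-[(tert-butyldimethylsilyl)peroxy]-2-hydroperoxy-2-methoxy-6,10,14-trimethylpentadeca-7,13-diene (both C2 epimers) | COC(C)(OO)CCC[C@H](C)/C=C\C[C@](C)(CCC=C(C)C)OO[Si](C)(C)C(C)(C)C
F2 | step 17 | (6S,7Z,10S)-10-[(tert-butyldimethylsilyl)peroxy]-2-methoxy-6,10,14-trimethyl-2-[(triethylsilyl)peroxy]pentadeca-7,13-diene (both C2 epimers) | COC(C)(OO[Si](CC)(CC)CC)CCC[C@H](C)/C=C\C[C@](C)(CCC=C(C)C)OO[Si](C)(C)C(C)(C)C
F3 | step 17 | (8S,9Z,12S)-12-[(tert-butyldimethylsilyl)peroxy]-4,8,12,16-tetramethyl-4-[(triethylsilyl)peroxy]heptadeca-1,9,15-triene (both C4 epimers) | C=CCC(C)(OO[Si](CC)(CC)CC)CCC[C@H](C)/C=C\C[C@](C)(CCC=C(C)C)OO[Si](C)(C)C(C)(C)C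
F4 | step 17 | (8S,9Z,12S)-12-[(tert-butyldimethylsilyl)peroxy]-4,8,12,16-tetramethyl-4-[(triethylsilyl)peroxy]heptadeca-9,15-dien-1-ol (both C4 epimers) | OCCCC(C)(OO[Si](CC)(CC)CC)CCC[C@H](C)/C=C\C[C@](C)(CCC=C(C)C)OO[Si](C)(C)C(C)(C)C
F5 | step 17 | (8S,9Z,12S)-12-[(tert-butyldimethylsilyl)peroxy]-4,8,12,16-tetramethyl-4-[(triethylsilyl)peroxy]heptadeca-9,15-dienal (both C4 epimers) | O=CCCC(C)(OO[Si](CC)(CC)CC)CCC[C@H](C)/C=C\C[C@](C)(CCC=C(C)C)OO[Si](C)(C)C(C)(C)C
F6 | step 17 | methyl (2E,10S,11Z,14S)-14-[(tert-butyldimethylsilyl)peroxy]-2,6,10,14,18-pentamethyl-6-[(triethylsilyl)peroxy]nonadeca-2,11,17-trienoate (both C6 epimers) | COC(=O)/C(C)=C/CCC(C)(OO[Si](CC)(CC)CC)CCC[C@H](C)/C=C\C[C@](C)(CCC=C(C)C)OO[Si](C)(C)C(C)(C)C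
F7 | step 17 | methyl (2E,10S,11Z,14S)-6,14-dihydroperoxy-2,6,10,14,18-pentamethylnonadeca-2,11,17-trienoate (both C6 epimers) | COC(=O)/C(C)=C/CCC(C)(OO)CCC[C@H](C)/C=C\C[C@](C)(CCC=C(C)C)OO
F8 | step 17 | methyl 2-[6-[(4S,5Z,8S)-8-hydroperoxy-4,8,12-trimethyltrideca-5,11-dien-1-yl]-6-methyl-1,2-dioxan-3-yl]propanoate (isomers at C2 and at ring C3 and C6) | COC(=O)C(C)C1CCC(C)(CCC[C@H](C)/C=C\C[C@](C)(CCC=C(C)C)OO)OO1
F0 | step 18 | none | none
F9 | step 11 | (3S)-3,7-dimethyl-3-[(2-{[(1R,2S)-2-phenylcyclohexyl]oxy}propan-2-yl)peroxy]oct-6-en-1-ol | OCC[C@](C)(CCC=C(C)C)OOC(C)(C)O[C@@H]1CCCC[C@H]1c1ccccc1
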